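The disconnection is the C7–C8 bond at the centre of the tetradecamethylene bridge of the 20-membered ring. This bond lies seven carbons from ring A and seven from ring B, remote from every heteroatom. Ring-closing olefin metathesis forms it as C7=C8 in one operation, with the bent diaryl ether (ring A–O–ring B) holding the two arms close. The precursor is a diaryl ether carrying two identical 1-acetoxyoct-7-enyl arms, made by Ullmann union of two bought benzaldehydes and one twofold Grignard addition. The benzylic acetoxy groups and the alkene are temporary: one neutral hydrogenation erases them together, and demethylation then frees the phenols.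

Key step: step 3

Remark: bridge carbons are numbered C1 (on ring B, the ring with two hydroxyls) to C14 (on ring A); the target is achiral, so the two carbinol centres from step 2 and the alkene geometry from step 3 are carried as mixtures because step 4 removes all of them.

Step 1
Reactants: 1 2-bromo-3,5-dimethoxybenzaldehyde; 2 3-hydroxy-5-methoxybenzaldehyde
Product: 3 2-(3-formyl-5-methoxyphenoxy)-3,5-dimethoxybenzaldehyde
Conditions: CuI (10 mol%), N,N-dimethylglycine hydrochloride (30 mol%), Cs2CO3, 1,4-dioxane, 100 °C
Reagents that add atoms: none
Why: Ullmann diaryl ether synthesis (copper-catalysed C–O coupling), in which the ortho-formyl group of 1 activates the flanked C–Br bond and guides copper to it, the phenoxide of 2 is unhindered, and neither aldehyde can enolise under carbonate base.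

Step 2
Reactants: 3 2-(3-formyl-5-methoxyphenoxy)-3,5-dimethoxybenzaldehyde; 4 7-bromohept-1-ene
Product: 7 1-{2-[3-(1-acetoxyoct-7-en-1-yl)-5-methoxyphenoxy]-3,5-dimethoxyphenyl}oct-7-en-1-yl acetate (diastereomer mixture), via hept-6-en-1-ylmagnesium bromide 5 (not isolated), via bis(bromomagnesium alkoxide) 6 (not isolated)
Conditions: 4, Mg, THF, 50 °C; then 3, THF, 0 °C to rt; then Ac2O, 0 °C to rt
Reagents that add atoms: acetic anhydride, CC(=O)OC(C)=O
Why: Twofold Grignard 1,2-addition to the two non-enolisable aryl aldehydes, followed by O-acylation of the magnesium alkoxides in the same flask, attaches both seven-carbon arms and activates both benzylic oxygens for later hydrogenolysis; the two carbinol stereocentres form without control and are carried as a mixture because step 4 deletes them.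

Step 3
Reactants: 7 diene diacetate
Product: 8 macrocyclic ene diacetate (20-membered ring with C7=C8 alkene and acetoxy groups at C1 and C14; E/Z and diastereomer mixture)
Conditions: second-generation Grubbs catalyst RuCl2(=CHPh)(H2IMes)(PCy3) (5 mol%), 1,4-benzoquinone (10 mol%), CH2Cl2 (1 mM, slow addition of 7), 40 °C
Reagents that add atoms: none
Why: Olefin metathesis by the Chauvin mechanism: the ruthenium carbene loads onto one terminal alkene of 7, forms a ruthenacyclobutane with the other and cycloreverts with release of ethene, so the C7=C8 bond is created as the ring closes. The closest known reaction type is ring-closing metathesis macrocyclisation of α,ω-dienes to large cyclophanes. The ring closed is the 20-membered macrocycle (fourteen bridge carbons, two atoms of ring B, the ether oxygen, three atoms of ring A), an end-to-end macrocyclisation of the two chain termini that is helped by the bent diaryl ether hinge and driven by loss of ethene. No stereocentre is formed, the C7=C8 geometry is not controlled and need not be, and the two acetoxy-bearing centres are spectators, since step 4 removes all three elements. The selectivity needed is ring closure over intermolecular oligomerisation, with no small-ring metathesis and no double-bond migration: high dilution with slow addition secures the first, benzoquinone suppresses migration, and the substrate secures the rest because each arm holds a single monosubstituted alkene six sp3 carbons away from its arene (the arms were attached by Grignard addition, not olefination, so no 1,7-diene exists that could extrude cyclohexene), while esters, aryl ethers and the diaryl ether are inert to the catalyst.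

Step 4
Reactants: 8 macrocyclic ene diacetate
Product: 10 tri-O-methyl ether of the target, via saturated macrocyclic diacetate 9 (not isolated)
Conditions: H2 (3 atm), 10% Pd/C, EtOH–EtOAc, rt to 40 °C
Reagents that add atoms: none
Why: Heterogeneous catalytic hydrogenation saturates the C7=C8 alkene and then cleaves both benzylic C–OAc bonds by hydrogenolysis under neutral conditions (no benzylic cation that ring A could trap), which erases the alkene geometry and both stereocentres.

Step 5
Reactants: 10 tri-O-methyl ether of the target
Product: 11 target macrocyclic diaryl ether triol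
Conditions: BBr3, CH2Cl2, −78 °C to rt; then H2O
Reagents that add atoms: none
Why: BBr3 demethylation (Lewis acid-mediated cleavage of aryl methyl ethers by bromide attack at methyl) frees the three phenols, while the diaryl ether offers no sp3 carbon for bromide and stays intact.

Compound list
1 | 2-bromo-3,5-dimethoxybenzaldehyde | O=Cc1cc(OC)cc(OC)c1Br | starting material
2 | 3-hydroxy-5-methoxybenzaldehyde | O=Cc1cc(O)cc(OC)c1 | starting material
3 | 2-(3-formyl-5-methoxyphenoxy)-3,5-dimethoxybenzaldehyde | O=Cc1cc(OC)cc(OC)c1Oc1cc(C=O)cc(OC)c1 | intermediate
4 | 7-bromohept-1-ene | C=CCCCCCBr | starting material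
5 | hept-6-en-1-ylmagnesium bromide (not isolated) | C=CCCCCC[Mg]Br | intermediate
6 | bis(bromomagnesium alkoxide) of the diene diol (not isolated) | C=CCCCCCC(O[Mg]Br)c1cc(OC)cc(OC)c1Oc1cc(C(O[Mg]Br)CCCCCC=C)cc(OC)c1 | intermediate
7 | 1-{2-[3-(1-acetoxyoct-7-en-1-yl)-5-methoxyphenoxy]-3,5-dimethoxyphenyl}oct-7-en-1-yl acetate (diastereomer mixture) | C=CCCCCCC(OC(C)=O)c1cc(OC)cc(OC)c1Oc1cc(C(OC(C)=O)CCCCCC=C)cc(OC)c1 | intermediate
8 | macrocyclic ene diacetate: 20-membered ring, C7=C8 alkene, OAc at C1 and C14, three OMe (E/Z and diastereomer mixture) | CC(=O)OC1CCCCCC=CCCCCCC(OC(C)=O)c2cc(OC)cc(c2)Oc2c(OC)cc(OC)cc21 | intermediate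
9 | saturated macrocyclic diacetate (not isolated; diastereomer mixture) | CC(=O)OC1CCCCCCCCCCCCC(OC(C)=O)c2cc(OC)cc(c2)Oc2c(OC)cc(OC)cc21 | intermediate
10 | tri-O-methyl ether of the target (saturated 20-membered diaryl ether macrocycle) | COc1cc2cc(c1)Oc1c(OC)cc(OC)cc1CCCCCCCCCCCCCC2 | intermediate
11 | target macrocyclic diaryl ether triol | Oc1cc2cc(c1)Oc1c(O)cc(O)cc1CCCCCCCCCCCCCC2 | target

Total step count: 5
Longest linear sequence: 5 steps (1 or 2 → 3 → 7 → 8 → 10 → 11)

Steps most likely to fail

Step 3 (key step). Intermolecular metathesis may outrun ring closure and give oligomers, and ruthenium hydride species may migrate the double bonds before closure and give ring-contracted homologues. The fallback replaces alkene by alkyne metathesis, which cannot migrate double bonds and closes the same ring at the same bond. It sets out from dialdehyde 3 and comes back at 10. Bought 8-bromooct-2-yne (CC#CCCCCCBr) would be converted with Mg in THF into oct-6-yn-1-ylmagnesium bromide F1. F1 would add twice to 3 to give the bis(bromomagnesium alkoxide) F2, which is acetylated in the same flask with Ac2O to the diyne diacetate F3. Ring-closing alkyne metathesis of F3 with Mo(≡CC6H4OMe-4)(OSiPh3)3 and 5 Å molecular sieves in toluene at 80 °C should give the C7≡C8 macrocyclic yne diacetate F4, the sieves taking up the but-2-yne. Hydrogenation of F4 under the conditions of step 4 passes through 9 and rejoins the route at 10.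

Step 1. Copper insertion into a C–Br bond flanked by CHO and OMe on an electron-rich ring may be slow, so protodebromination and base-induced loss of aldehyde may compete. The fallback drops copper and uses uncatalysed nucleophilic aromatic substitution of a fluoride. It sets out from phenol 2 and comes back at 3. Bought 3,5-dimethoxybenzaldehyde (COc1cc(C=O)cc(OC)c1) would be fluorinated with Selectfluor in MeCN at rt, at the position between CHO and OMe, to give 2-fluoro-3,5-dimethoxybenzaldehyde F5. Heating F5 with 2 and K2CO3 in DMF at 120 °C, with the ortho-formyl group stabilising the Meisenheimer intermediate, should give dialdehyde 3.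

Step 4. After fast saturation of the alkene, hydrogenolysis of the benzylic C–OAc bonds may stall, most likely on the ring-A side, where no donor stands ortho or para to the benzylic carbon. The fallback removes the oxygens through the ketone oxidation level without any benzylic cation. It sets out from the saturated diacetate 9 (then isolated) and comes back at 10. Methanolysis (K2CO3, MeOH, rt) would give the saturated macrocyclic diol F6, and Dess–Martin periodinane in CH2Cl2 the saturated macrocyclic diketone F7. Huang-Minlon Wolff–Kishner reduction (N2H4·H2O, KOH, diethylene glycol, 130 then 190 °C) would form the bis-hydrazone F8 in the flask, which loses dinitrogen to give 10. Any partial demethylation under the hot base converges in step 5.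

Further compounds
F1 | step 3 | oct-6-yn-1-ylmagnesium bromide | CC#CCCCCC[Mg]Br
F2 | step 3 | bis(bromomagnesium alkoxide) of the diyne diol | CC#CCCCCCC(O[Mg]Br)c1cc(OC)cc(OC)c1Oc1cc(C(O[Mg]Br)CCCCCC#CC)cc(OC)c1
F3 | step 3 | 1-{2-[3-(1-acetoxynon-7-yn-1-yl)-5-methoxyphenoxy]-3,5-dimethoxyphenyl}non-7-yn-1-yl acetate | CC#CCCCCCC(OC(C)=O)c1cc(OC)cc(OC)c1Oc1cc(C(OC(C)=O)CCCCCC#CC)cc(OC)c1
F4 | step 3 | macrocyclic yne diacetate (20-membered ring, C7≡C8) | CC(=O)OC1CCCCCC#CCCCCCC(OC(C)=O)c2cc(OC)cc(c2)Oc2c(OC)cc(OC)cc21
F5 | step 1 | 2-fluoro-3,5-dimethoxybenzaldehyde | O=Cc1cc(OC)cc(OC)c1F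
F6 | step 4 | saturated macrocyclic diol | OC1CCCCCCCCCCCCC(O)c2cc(OC)cc(c2)Oc2c(OC)cc(OC)cc21
F7 | step 4 | saturated macrocyclic diketone | O=C1CCCCCCCCCCCCC(=O)c2cc(OC)cc(c2)Oc2c(OC)cc(OC)cc21
F8 | step 4 | bis-hydrazone of the diketone | NN=C1CCCCCCCCCCCCC(=NN)c2cc(OC)cc(c2)Oc2c(OC)cc(OC)cc21
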